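## Retrosynthetic overview

- Feature: in the target γ-lactone (ring O1–C2–C3–C4–C5) the carbonyl carbon C2 is γ to O1 and also γ to O6, the hydroxyl oxygen on the benzylic carbon C6 of the C4 side chain. The isomeric γ-lactone closed on O6 (ring O6–C2–C3–C4–C6) carries the C6 aryl group and the C4 oxymethyl group cis, and these cover one face of C3.
- Backwards from the target: phenol desilylation; O6 → O1 acyl shift; bond from the C3 methylene carbon to the second arene by cuprate opening of a spiro-oxirane; C3–O and CH2–O bonds by nucleophilic epoxidation of the 3-methylene isomeric lactone.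
- The 3-methylene lactone comes from α-methylenation of the cis lactone, which comes from oxidative cleavage of an allyl group after an auxiliary-controlled anti-aldol reaction of silylated vanillin that sets C4 and C6.
- Ring order: isomeric γ-lactone (step 6), oxirane (step 8, opened in step 10), target γ-lactone (step 12).

Key step: step 8

Remark: the atom labels O1, C2–C6 and O6 follow the target and are kept for the same atoms in every intermediate, while compound names use their own locants. Assumption: the magnesium-catalysed anti-aldol reaction is taken to follow the facial sense of the chelated oxazolidinone enolate (attack opposite the benzyl group), which calls for the (R)-auxiliary.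

## Route

Step 1
Reactants: 1 vanillin
Product: 2 3-methoxy-4-(triisopropylsilyloxy)benzaldehyde
Conditions: TIPSCl, imidazole, DMF, rt
Reagents that add atoms: triisopropylsilyl chloride, CC(C)[Si](Cl)(C(C)C)C(C)C
Why: Imidazole-promoted O-silylation of the phenol; TIPS is chosen because an aryl TIPS ether should withstand the amine bases, hydride, lithium amide, lithium peroxide and cuprate of the later steps, and no stereocentre is involved.

Step 2
Reactants: 3 (R)-4-benzyloxazolidin-2-one; 4 pent-4-enoyl chloride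
Product: 5 (R)-4-benzyl-3-(pent-4-enoyl)oxazolidin-2-one
Conditions: n-BuLi, THF, −78 °C; then 4, −78 → 0 °C
Reagents that add atoms: none
Why: N-Acylation of the lithiated oxazolidinone by the acid chloride (standard loading of an Evans auxiliary); the auxiliary stereocentre is not touched.

Step 3
Reactants: 5 (R)-4-benzyl-3-(pent-4-enoyl)oxazolidin-2-one; 2 3-methoxy-4-(triisopropylsilyloxy)benzaldehyde
Product: 7 (R)-4-benzyl-3-[(2S)-2-[(R)-hydroxy[3-methoxy-4-(triisopropylsilyloxy)phenyl]methyl]pent-4-enoyl]oxazolidin-2-one, via trimethylsilyl ether 6 (not isolated)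
Conditions: MgCl2 (0.2 equiv), Et3N, TMSCl, EtOAc, rt; then 1 M HCl, THF, 0 °C
Reagents that add atoms: none
Why: MgCl2-catalysed Evans anti-aldol reaction: soft enolisation gives the magnesium-chelated Z-enolate of 5, which should add to the non-enolisable aldehyde through a boat-like transition state on the face opposite the benzyl group of the (R)-auxiliary, setting the future C4 (2S in the acyl chain) and C6 (R) anti to each other, while TMSCl silylates the aldolate to turn the magnesium over and the labile TMS ether is cleaved by dilute acid.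

Step 4
Reactants: 7 (R)-4-benzyl-3-[(2S)-2-[(R)-hydroxy[3-methoxy-4-(triisopropylsilyloxy)phenyl]methyl]pent-4-enoyl]oxazolidin-2-one
Product: 8 (1R,2R)-1-[3-methoxy-4-(triisopropylsilyloxy)phenyl]-2-(prop-2-en-1-yl)propane-1,3-diol
Conditions: LiBH4, MeOH (1 equiv), Et2O, 0 °C
Reagents that add atoms: none
Why: Reductive cleavage of the N-acyloxazolidinone with LiBH4 (hydride attack at the exocyclic imide carbonyl) gives the primary alcohol and returns auxiliary 3 without touching the two stereocentres, the alkene or the aryl silyl ether.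

Step 5
Reactants: 8 (1R,2R)-1-[3-methoxy-4-(triisopropylsilyloxy)phenyl]-2-(prop-2-en-1-yl)propane-1,3-diol
Product: 9 (1R,2R)-2-[(tert-butyldimethylsilyloxy)methyl]-1-[3-methoxy-4-(triisopropylsilyloxy)phenyl]pent-4-en-1-ol
Conditions: TBSCl, imidazole, CH2Cl2, 0 °C
Reagents that add atoms: tert-butyldimethylsilyl chloride, CC(C)(C)[Si](C)(C)Cl
Why: Sterically controlled monosilylation: the primary hydroxyl reacts far faster than the secondary benzylic one, so the future O1 is masked and only O6 can close the lactone in the next step.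

Step 6
Reactants: 9 (1R,2R)-2-[(tert-butyldimethylsilyloxy)methyl]-1-[3-methoxy-4-(triisopropylsilyloxy)phenyl]pent-4-en-1-ol
Product: 11 (4R,5R)-4-[(tert-butyldimethylsilyloxy)methyl]-5-[3-methoxy-4-(triisopropylsilyloxy)phenyl]dihydrofuran-2(3H)-one, via lactol 10 (not isolated)
Conditions: OsO4 (cat.), NaIO4, 2,6-lutidine, dioxane/H2O, rt; then TEMPO (cat.), PhI(OAc)2, CH2Cl2, rt
Reagents that add atoms: sodium periodate, [Na+].[O-]I(=O)(=O)=O (terminal source of the carbonyl oxygen, delivered through OsO4)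
Why: Lemieux–Johnson cleavage of the terminal alkene gives the γ-hydroxy aldehyde, which closes on O6 to lactol 10, and TEMPO/PhI(OAc)2 oxidation of the lactol gives the isomeric γ-lactone (ring O6–C2–C3–C4–C6) in which the anti-aldol relationship appears as cis aryl and silyloxymethyl groups; no stereocentre is touched.

Step 7
Reactants: 11 (4R,5R)-4-[(tert-butyldimethylsilyloxy)methyl]-5-[3-methoxy-4-(triisopropylsilyloxy)phenyl]dihydrofuran-2(3H)-one
Product: 14 (4R,5R)-4-[(tert-butyldimethylsilyloxy)methyl]-5-[3-methoxy-4-(triisopropylsilyloxy)phenyl]-3-methylenedihydrofuran-2(3H)-one, via Mannich base 12 (not isolated), via trimethylammonium iodide 13 (not isolated)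
Conditions: LDA, THF, −78 °C; CH2=NMe2+ I−, −78 °C → rt; MeI, MeOH, rt; NaHCO3 (aq), CH2Cl2, rt
Reagents that add atoms: Eschenmoser's salt (N,N-dimethylmethyleneiminium iodide), C=[N+](C)C.[I-]
Why: Eschenmoser methylenation: the lithium enolate of the lactone undergoes a Mannich reaction with the iminium salt, N-methylation turns the amine into a leaving group and E1cB elimination gives the exocyclic alkene; C4 and C6 are not α to the carbonyl and cannot epimerise.

Step 8
Reactants: 14 (4R,5R)-4-[(tert-butyldimethylsilyloxy)methyl]-5-[3-methoxy-4-(triisopropylsilyloxy)phenyl]-3-methylenedihydrofuran-2(3H)-one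
Product: 16 (3R,6R,7R)-7-[(tert-butyldimethylsilyloxy)methyl]-6-[3-methoxy-4-(triisopropylsilyloxy)phenyl]-1,5-dioxaspiro[2.4]heptan-4-one (oxirane oxygen trans to both ring substituents), via lithium peroxy enolate 15 (not isolated)
Conditions: t-BuOOH (anhydrous, decane), n-BuLi, THF, −78 °C; then 14, −78 → 0 °C; H2O
Reagents that add atoms: tert-butyl hydroperoxide, CC(C)(C)OO
Why: The tert-butylperoxide anion adds 1,4 to the exocyclic methylene to give lactone enolate 15, whose C3 then displaces tert-butoxide at the proximal peroxide oxygen, so the CH2–O bond forms first and the C3–O bond second; this is a Weitz–Scheffer epoxidation, the known mode of epoxidation of α-methylene-γ-butyrolactones and enoates with lithium tert-butylperoxide. The oxirane is closed by 3-exo-tet attack of the enolate carbon on oxygen. The only new stereocentre is C3: the peroxymethyl arm lies in the enolate plane and its O–O bond can reach the geometry needed for displacement only over the ring face that is not covered by the cis C4 silyloxymethyl and C6 aryl groups, so the oxygen should arrive trans to both. The step needs this facial selectivity and chemoselectivity for conjugate over acyl attack; the first rests on the two cis substituents (the C4 group sits next to C3), the second on the lithium peroxide in aprotic THF at low temperature, and because the peroxide addition is reversible only the ring closure decides the outcome. C4 and C6 are not enolisable and stay untouched.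

Step 9
Reactants: 17 4-bromo-2-methoxyphenol
Product: 18 (4-bromo-2-methoxyphenoxy)triisopropylsilane
Conditions: TIPSCl, imidazole, DMF, rt
Reagents that add atoms: triisopropylsilyl chloride, CC(C)[Si](Cl)(C(C)C)C(C)C
Why: Imidazole-promoted O-silylation of the phenol so that the bromide can be lithiated in step 10; TIPS matches the group on the other arene so that both fall in the last step.

Step 10
Reactants: 16 (3R,6R,7R)-7-[(tert-butyldimethylsilyloxy)methyl]-6-[3-methoxy-4-(triisopropylsilyloxy)phenyl]-1,5-dioxaspiro[2.4]heptan-4-one; 18 (4-bromo-2-methoxyphenoxy)triisopropylsilane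
Product: 21 (3S,4R,5R)-4-[(tert-butyldimethylsilyloxy)methyl]-3-hydroxy-3-[3-methoxy-4-(triisopropylsilyloxy)benzyl]-5-[3-methoxy-4-(triisopropylsilyloxy)phenyl]dihydrofuran-2(3H)-one, via aryllithium 19 (not isolated), via lithium diarylcuprate 20 (not isolated)
Conditions: 18 (2.4 equiv), t-BuLi (4.8 equiv), Et2O, −78 °C; CuI (1.2 equiv), −78 → −30 °C; then 16, −78 → −20 °C; NH4Cl (aq)
Reagents that add atoms: none
Why: Bromine–lithium exchange and transmetalation to CuI give the Gilman diarylcuprate 20, which opens the 2,2-disubstituted glycidic-type oxirane by SN2 attack at its unsubstituted methylene carbon (the spiro carbon is quaternary and α to the carbonyl), so the C3–O bond and with it the C3 configuration from step 8 are kept, while a cuprate should not attack the lactone carbonyl at low temperature.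

Step 11
Reactants: 21 (3S,4R,5R)-4-[(tert-butyldimethylsilyloxy)methyl]-3-hydroxy-3-[3-methoxy-4-(triisopropylsilyloxy)benzyl]-5-[3-methoxy-4-(triisopropylsilyloxy)phenyl]dihydrofuran-2(3H)-one
Product: 22 (3S,4R,5R)-3-hydroxy-4-(hydroxymethyl)-3-[3-methoxy-4-(triisopropylsilyloxy)benzyl]-5-[3-methoxy-4-(triisopropylsilyloxy)phenyl]dihydrofuran-2(3H)-one
Conditions: HF·pyridine, pyridine, THF, 0 °C → rt
Reagents that add atoms: none
Why: Acidic fluoride desilylation: under HF·pyridine an alkyl TBS ether is cleaved much faster than an aryl TIPS ether, so only the primary hydroxyl (the future O1) is set free and no stereocentre is affected.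

Step 12
Reactants: 22 (3S,4R,5R)-3-hydroxy-4-(hydroxymethyl)-3-[3-methoxy-4-(triisopropylsilyloxy)benzyl]-5-[3-methoxy-4-(triisopropylsilyloxy)phenyl]dihydrofuran-2(3H)-one
Product: 23 (3S,4R)-3-hydroxy-4-[(R)-hydroxy[3-methoxy-4-(triisopropylsilyloxy)phenyl]methyl]-3-[3-methoxy-4-(triisopropylsilyloxy)benzyl]dihydrofuran-2(3H)-one
Conditions: DBU (0.2 equiv), CH2Cl2, rt
Reagents that add atoms: none
Why: Base-catalysed translactonisation (intramolecular transesterification through a bicyclic tetrahedral intermediate): the primary hydroxyl attacks C2 and the acyl group moves from O6 to O1, which should be favoured because a ring with three contiguous cis substituents closed on a secondary benzylic oxygen is exchanged for one closed on a primary oxygen with the arylmethyl group trans to the C4 side chain; only the acyl C–O bond is broken, so C3, C4 and C6 keep their configuration, and the position of the equilibrium remains to be confirmed.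

Step 13
Reactants: 23 (3S,4R)-3-hydroxy-4-[(R)-hydroxy[3-methoxy-4-(triisopropylsilyloxy)phenyl]methyl]-3-[3-methoxy-4-(triisopropylsilyloxy)benzyl]dihydrofuran-2(3H)-one
Product: 24 (3S,4R)-3-hydroxy-3-(4-hydroxy-3-methoxybenzyl)-4-[(R)-hydroxy(4-hydroxy-3-methoxyphenyl)methyl]dihydrofuran-2(3H)-one
Conditions: TBAF, AcOH (1:1), THF, 0 °C
Reagents that add atoms: none
Why: Fluoride cleavage of the two aryl silyl ethers, buffered with acetic acid so that no phenoxide forms that could trigger quinone methide formation at C6 or a reverse acyl shift; the stereocentres are untouched.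

## Compound list

1 | vanillin | COc1cc(C=O)ccc1O | starting material
2 | 3-methoxy-4-(triisopropylsilyloxy)benzaldehyde | COc1cc(C=O)ccc1O[Si](C(C)C)(C(C)C)C(C)C | intermediate
3 | (R)-4-benzyloxazolidin-2-one | O=C1N[C@H](Cc2ccccc2)CO1 | starting material
4 | pent-4-enoyl chloride | C=CCCC(=O)Cl | starting material
5 | (R)-4-benzyl-3-(pent-4-enoyl)oxazolidin-2-one | C=CCCC(=O)N1[C@H](Cc2ccccc2)COC1=O | intermediate
6 | (R)-4-benzyl-3-[(2S)-2-[(R)-[3-methoxy-4-(triisopropylsilyloxy)phenyl](trimethylsilyloxy)methyl]pent-4-enoyl]oxazolidin-2-one | C=CC[C@H](C(=O)N1[C@H](Cc2ccccc2)COC1=O)[C@@H](O[Si](C)(C)C)c1ccc(O[Si](C(C)C)(C(C)C)C(C)C)c(OC)c1 | intermediate (not isolated)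
7 | (R)-4-benzyl-3-[(2S)-2-[(R)-hydroxy[3-methoxy-4-(triisopropylsilyloxy)phenyl]methyl]pent-4-enoyl]oxazolidin-2-one | C=CC[C@H](C(=O)N1[C@H](Cc2ccccc2)COC1=O)[C@@H](O)c1ccc(O[Si](C(C)C)(C(C)C)C(C)C)c(OC)c1 | intermediate
8 | (1R,2R)-1-[3-methoxy-4-(triisopropylsilyloxy)phenyl]-2-(prop-2-en-1-yl)propane-1,3-diol | C=CC[C@H](CO)[C@@H](O)c1ccc(O[Si](C(C)C)(C(C)C)C(C)C)c(OC)c1 | intermediate
9 | (1R,2R)-2-[(tert-butyldimethylsilyloxy)methyl]-1-[3-methoxy-4-(triisopropylsilyloxy)phenyl]pent-4-en-1-ol | C=CC[C@H](CO[Si](C)(C)C(C)(C)C)[C@@H](O)c1ccc(O[Si](C(C)C)(C(C)C)C(C)C)c(OC)c1 | intermediate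
10 | (4R,5R)-4-[(tert-butyldimethylsilyloxy)methyl]-5-[3-methoxy-4-(triisopropylsilyloxy)phenyl]tetrahydrofuran-2-ol (anomer mixture) | OC1C[C@H](CO[Si](C)(C)C(C)(C)C)[C@H](c2ccc(O[Si](C(C)C)(C(C)C)C(C)C)c(OC)c2)O1 | intermediate (not isolated)
11 | (4R,5R)-4-[(tert-butyldimethylsilyloxy)methyl]-5-[3-methoxy-4-(triisopropylsilyloxy)phenyl]dihydrofuran-2(3H)-one (aryl and silyloxymethyl cis) | O=C1C[C@H](CO[Si](C)(C)C(C)(C)C)[C@H](c2ccc(O[Si](C(C)C)(C(C)C)C(C)C)c(OC)c2)O1 | intermediate
12 | (4R,5R)-4-[(tert-butyldimethylsilyloxy)methyl]-3-[(dimethylamino)methyl]-5-[3-methoxy-4-(triisopropylsilyloxy)phenyl]dihydrofuran-2(3H)-one (C3 epimers) | CN(C)CC1C(=O)O[C@@H](c2ccc(O[Si](C(C)C)(C(C)C)C(C)C)c(OC)c2)[C@H]1CO[Si](C)(C)C(C)(C)C | intermediate (not isolated)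
13 | trimethylammonium iodide of 12, N-methylated at nitrogen | C[N+](C)(C)CC1C(=O)O[C@@H](c2ccc(O[Si](C(C)C)(C(C)C)C(C)C)c(OC)c2)[C@H]1CO[Si](C)(C)C(C)(C)C.[I-] | intermediate (not isolated)
14 | (4R,5R)-4-[(tert-butyldimethylsilyloxy)methyl]-5-[3-methoxy-4-(triisopropylsilyloxy)phenyl]-3-methylenedihydrofuran-2(3H)-one | C=C1C(=O)O[C@@H](c2ccc(O[Si](C(C)C)(C(C)C)C(C)C)c(OC)c2)[C@H]1CO[Si](C)(C)C(C)(C)C | intermediate (key-step precursor)
15 | lithium enolate of the 3-(tert-butylperoxymethyl) lactone | CC(C)(C)OOCC1=C([O-])O[C@@H](c2ccc(O[Si](C(C)C)(C(C)C)C(C)C)c(OC)c2)[C@H]1CO[Si](C)(C)C(C)(C)C.[Li+] | intermediate (not isolated)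
16 | (3R,6R,7R)-7-[(tert-butyldimethylsilyloxy)methyl]-6-[3-methoxy-4-(triisopropylsilyloxy)phenyl]-1,5-dioxaspiro[2.4]heptan-4-one | C1O[C@@]12C(=O)O[C@@H](c3ccc(O[Si](C(C)C)(C(C)C)C(C)C)c(OC)c3)[C@H]2CO[Si](C)(C)C(C)(C)C | intermediate (key-step product)
17 | 4-bromo-2-methoxyphenol | COc1cc(Br)ccc1O | starting material
18 | (4-bromo-2-methoxyphenoxy)triisopropylsilane | COc1cc(Br)ccc1O[Si](C(C)C)(C(C)C)C(C)C | intermediate
19 | [3-methoxy-4-(triisopropylsilyloxy)phenyl]lithium | [Li]c1ccc(O[Si](C(C)C)(C(C)C)C(C)C)c(OC)c1 | intermediate (not isolated)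
20 | lithium bis[3-methoxy-4-(triisopropylsilyloxy)phenyl]cuprate | [Li+].COc1cc([Cu-]c2ccc(O[Si](C(C)C)(C(C)C)C(C)C)c(OC)c2)ccc1O[Si](C(C)C)(C(C)C)C(C)C | intermediate (not isolated)
21 | (3S,4R,5R)-4-[(tert-butyldimethylsilyloxy)methyl]-3-hydroxy-3-[3-methoxy-4-(triisopropylsilyloxy)benzyl]-5-[3-methoxy-4-(triisopropylsilyloxy)phenyl]dihydrofuran-2(3H)-one | O[C@]1(Cc2ccc(O[Si](C(C)C)(C(C)C)C(C)C)c(OC)c2)C(=O)O[C@@H](c2ccc(O[Si](C(C)C)(C(C)C)C(C)C)c(OC)c2)[C@H]1CO[Si](C)(C)C(C)(C)C | intermediate
22 | (3S,4R,5R)-3-hydroxy-4-(hydroxymethyl)-3-[3-methoxy-4-(triisopropylsilyloxy)benzyl]-5-[3-methoxy-4-(triisopropylsilyloxy)phenyl]dihydrofuran-2(3H)-one | O[C@]1(Cc2ccc(O[Si](C(C)C)(C(C)C)C(C)C)c(OC)c2)C(=O)O[C@@H](c2ccc(O[Si](C(C)C)(C(C)C)C(C)C)c(OC)c2)[C@H]1CO | intermediate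
23 | (3S,4R)-3-hydroxy-4-[(R)-hydroxy[3-methoxy-4-(triisopropylsilyloxy)phenyl]methyl]-3-[3-methoxy-4-(triisopropylsilyloxy)benzyl]dihydrofuran-2(3H)-one | COc1cc(C[C@@]2(O)C(=O)OC[C@@H]2[C@@H](O)c2ccc(O[Si](C(C)C)(C(C)C)C(C)C)c(OC)c2)ccc1O[Si](C(C)C)(C(C)C)C(C)C | intermediate
24 | (3S,4R)-3-hydroxy-3-(4-hydroxy-3-methoxybenzyl)-4-[(R)-hydroxy(4-hydroxy-3-methoxyphenyl)methyl]dihydrofuran-2(3H)-one | COc1cc(C[C@@]2(O)C(=O)OC[C@@H]2[C@@H](O)c2ccc(O)c(OC)c2)ccc1O | target

## Step count and risks

Total step count: 13. Longest linear sequence: 11 steps (vanillin to 24 through steps 1, 3–8 and 10–13).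

Steps most likely to fail:

Step 8. The oxirane closure may show poor facial selectivity, the peroxide may attack the lactone carbonyl, or the reaction may stop at the conjugate adduct. Fallback: setting out from 14, the C3–O bond is made by electrophilic dihydroxylation instead (OsO4 cat., N-methylmorpholine N-oxide, acetone/H2O), which should also add from the face away from the two cis substituents and give the (3R,4R,5R)-3-hydroxy-3-(hydroxymethyl) lactone F1. Selective sulfonylation of the primary hydroxyl (TsCl, Et3N, DMAP cat., CH2Cl2, 0 °C) gives the primary p-toluenesulfonate F2. Displacement by the tertiary alkoxide (K2CO3, MeCN, rt) closes the same oxirane with the C3–O bond retained, and the route is rejoined at 16.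

Step 10. SN2 attack at the oxirane methylene may be slow, because that carbon lies on the ring face next to the C4 silyloxymethyl group, and reductive opening or carbonyl addition may compete. Fallback: setting out from 14, the two bonds at C3 are made in the opposite order. Conjugate addition of cuprate 20 (made from 18 as in step 10; TMSCl, THF, −78 °C) and protonation give the (4R,5R)-3-(arylmethyl) lactone F3 as C3 epimers. Deprotonation (KN(SiMe3)2, THF, −78 °C) and enolate hydroxylation with 2-(phenylsulfonyl)-3-phenyloxaziridine, which should again occur on the face away from the C4 and C6 substituents, rejoin the route at 21.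

Step 12. The lactone equilibrium may lie on the side of 22, or the acyl shift through the strained bicyclic intermediate may be slow. Fallback: setting out from 22, the ring is closed by O-alkylation and no longer depends on an equilibrium. Selective sulfonylation of the primary hydroxyl (TsCl, pyridine, 0 °C) gives the primary p-toluenesulfonate F4. LiOH (1 equiv, THF/H2O, 0 °C) opens the lactone to the lithium carboxylate F5, whose carboxylate displaces the sulfonate at the primary, non-stereogenic carbon (5-exo-tet) and rejoins the route at 23.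

## Further compounds

F1 | step 8 | (3R,4R,5R)-4-[(tert-butyldimethylsilyloxy)methyl]-3-hydroxy-3-(hydroxymethyl)-5-[3-methoxy-4-(triisopropylsilyloxy)phenyl]dihydrofuran-2(3H)-one | OC[C@@]1(O)C(=O)O[C@@H](c2ccc(O[Si](C(C)C)(C(C)C)C(C)C)c(OC)c2)[C@H]1CO[Si](C)(C)C(C)(C)C
F2 | step 8 | (3R,4R,5R)-4-[(tert-butyldimethylsilyloxy)methyl]-3-hydroxy-5-[3-methoxy-4-(triisopropylsilyloxy)phenyl]-3-[(p-tolylsulfonyloxy)methyl]dihydrofuran-2(3H)-one | Cc1ccc(S(=O)(=O)OC[C@@]2(O)C(=O)O[C@@H](c3ccc(O[Si](C(C)C)(C(C)C)C(C)C)c(OC)c3)[C@H]2CO[Si](C)(C)C(C)(C)C)cc1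
F3 | step 10 | (4R,5R)-4-[(tert-butyldimethylsilyloxy)methyl]-3-[3-methoxy-4-(triisopropylsilyloxy)benzyl]-5-[3-methoxy-4-(triisopropylsilyloxy)phenyl]dihydrofuran-2(3H)-one (C3 epimers) | COc1cc(CC2C(=O)O[C@@H](c3ccc(O[Si](C(C)C)(C(C)C)C(C)C)c(OC)c3)[C@H]2CO[Si](C)(C)C(C)(C)C)ccc1O[Si](C(C)C)(C(C)C)C(C)C
F4 | step 12 | (3S,4R,5R)-3-hydroxy-3-[3-methoxy-4-(triisopropylsilyloxy)benzyl]-5-[3-methoxy-4-(triisopropylsilyloxy)phenyl]-4-[(p-tolylsulfonyloxy)methyl]dihydrofuran-2(3H)-one | O[C@]1(Cc2ccc(O[Si](C(C)C)(C(C)C)C(C)C)c(OC)c2)C(=O)O[C@@H](c2ccc(O[Si](C(C)C)(C(C)C)C(C)C)c(OC)c2)[C@H]1COS(=O)(=O)c1ccc(C)cc1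
F5 | step 12 | lithium (2S,3R,4R)-2,4-dihydroxy-2-[3-methoxy-4-(triisopropylsilyloxy)benzyl]-4-[3-methoxy-4-(triisopropylsilyloxy)phenyl]-3-[(p-tolylsulfonyloxy)methyl]butanoate | COc1cc(C[C@@](O)(C(=O)[O-])[C@H](COS(=O)(=O)c2ccc(C)cc2)[C@@H](O)c2ccc(O[Si](C(C)C)(C(C)C)C(C)C)c(OC)c2)ccc1O[Si](C(C)C)(C(C)C)C(C)C.[Li+]
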